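Everything rests on cutting the C7–H bond last: C7 is taken back to an aryl ketone and C9 to an ester, so that C8, held between the ring A (syringyl) carbonyl and the ester carbonyl and already carrying the 2,6-dimethoxyaryl ether of ring B, is an acidic methine that racemises freely. A single ruthenium-catalysed asymmetric transfer hydrogenation with dynamic kinetic resolution should then set both C7 and C8 of the threo pair from the racemate in one operation. Its precursor, a racemic α-aryloxy β-keto ester, is assembled convergently by rhodium-carbenoid O–H insertion of a diazo keto ester into a hindered phenol; ester reduction and debenzylation complete the route.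

Key step: step 6

Remark: lignan numbering is used (C7 benzylic carbinol carbon, C8 aryloxy-bearing carbon, C9 CH2OH carbon; ring A is the 4-hydroxy-3,5-dimethoxyphenyl ring, ring B the 2,6-dimethoxy-4-(3-hydroxypropyl)phenoxy ring), and the usual aryl ketone facial rule of the TsDPEN catalyst is assumed to hold for this substrate.

Step 1
Reactants: 1 acetosyringone (1-(4-hydroxy-3,5-dimethoxyphenyl)ethan-1-one)
Product: 2 1-(4-benzyloxy-3,5-dimethoxyphenyl)ethan-1-one
Conditions: BnBr (1.2 equiv), K2CO3 (2 equiv), DMF, 60 °C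
Reagents that add atoms: benzyl bromide, BrCc1ccccc1
Why: Williamson etherification of the para-acyl phenoxide with a benzylic halide proceeds despite the two ortho methoxy groups and installs an ether that tolerates the base, carbenoid, transfer-hydrogenation and hydride steps that follow.

Step 2
Reactants: 2 1-(4-benzyloxy-3,5-dimethoxyphenyl)ethan-1-one
Product: 3 ethyl 3-(4-benzyloxy-3,5-dimethoxyphenyl)-3-oxopropanoate
Conditions: NaH (2.5 equiv), (EtO)2CO (3 equiv), toluene, reflux; then 1 M HCl, 0 °C
Reagents that add atoms: diethyl carbonate, CCOC(=O)OCC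
Why: crossed Claisen condensation of the methyl ketone enolate with non-enolisable diethyl carbonate, pulled to completion by deprotonation of the β-keto ester formed, brings in C9 at the ester oxidation level.

Step 3
Reactants: 3 ethyl 3-(4-benzyloxy-3,5-dimethoxyphenyl)-3-oxopropanoate
Product: 4 ethyl 2-diazo-3-(4-benzyloxy-3,5-dimethoxyphenyl)-3-oxopropanoate
Conditions: 4-acetamidobenzenesulfonyl azide (1.2 equiv), Et3N (1.5 equiv), MeCN, 0 °C to rt
Reagents that add atoms: 4-acetamidobenzenesulfonyl azide, CC(=O)Nc1ccc(cc1)S(=O)(=O)N=[N+]=[N-]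
Why: Regitz diazo transfer to the doubly activated methylene, deprotonated by Et3N, should give a stable acceptor/acceptor diazo compound with an easily removed sulfonamide as the only co-product.

Step 4
Reactants: 5 sinapic acid ((E)-3-(4-hydroxy-3,5-dimethoxyphenyl)prop-2-enoic acid)
Product: 7 methyl 3-(4-hydroxy-3,5-dimethoxyphenyl)propanoate, via dihydrosinapic acid 6 (not isolated)
Conditions: H2 (1 atm), 10% Pd/C, MeOH, rt; filter; then H2SO4 (cat.), reflux
Reagents that add atoms: methanol, CO
Why: heterogeneous hydrogenation of the cinnamic alkene followed in the same methanol solution by Fischer esterification leaves the phenol as the only O–H group, so that the carbenoid of step 5 has a single insertion site.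

Step 5
Reactants: 4 ethyl 2-diazo-3-(4-benzyloxy-3,5-dimethoxyphenyl)-3-oxopropanoate; 7 methyl 3-(4-hydroxy-3,5-dimethoxyphenyl)propanoate
Product: 8 ethyl 3-(4-benzyloxy-3,5-dimethoxyphenyl)-2-[2,6-dimethoxy-4-(3-methoxy-3-oxopropyl)phenoxy]-3-oxopropanoate (racemic; C8 configurationally labile)
Conditions: Rh2(OAc)4 (1 mol %), 7 (1.3 equiv), toluene, 80 °C, slow addition of 4
Reagents that add atoms: none
Why: rhodium-carbenoid O–H insertion, in which the electrophilic dirhodium carbenoid from 4 is trapped by the phenol oxygen as an oxonium ylide that collapses by proton transfer, forms the hindered C8–O aryl ether under neutral conditions and joins the two arene fragments.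

Step 6
Reactants: 8 ethyl 3-(4-benzyloxy-3,5-dimethoxyphenyl)-2-[2,6-dimethoxy-4-(3-methoxy-3-oxopropyl)phenoxy]-3-oxopropanoate
Product: 9 ethyl (2S,3R)-3-(4-benzyloxy-3,5-dimethoxyphenyl)-2-[2,6-dimethoxy-4-(3-methoxy-3-oxopropyl)phenoxy]-3-hydroxypropanoate
Conditions: RuCl(p-cymene)[(S,S)-TsDPEN] (2 mol %), HCO2H/Et3N (5:2), CH2Cl2, 30 °C
Reagents that add atoms: none
Why: Asymmetric transfer hydrogenation with dynamic kinetic resolution: formate turns the precatalyst into the 18-electron hydride RuH(p-cymene)[(S,S)-TsDPEN], which hands its Ru–H and N–H hydrogens to the C7 carbonyl in a concerted six-membered outer-sphere transition state, while the C8 enantiomers of 8 keep interconverting through the enol of the keto ester faster than either is reduced. The closest known reaction type is the transfer hydrogenation of racemic α-alkoxy β-keto esters to syn α-alkoxy β-hydroxy esters with TsDPEN complexes of divalent ruthenium, applied here to an α-aryloxy member of the class; no ring is closed. C7 is set by the catalyst: by the usual aryl ketone rule (CH/π contact of p-cymene with ring A) the (S,S)-ligand should deliver hydride to the face that gives the (R)-carbinol. C8 is set by the substrate: the saturated metal offers no site for chelation, so the faster-reacting enantiomer should be the one that holds the C8–OAr bond anti to the incoming hydride (polar Felkin–Anh), which leads to the syn (2S,3R), that is threo, isomer. The two selectivities required, syn over anti and a single ketone face, are thus secured by the free epimerisation of the C8 methine flanked by ketone and ester and by the chiral diamine, and after reduction C8 is alpha to one ester only and stays fixed in the acidic medium.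

Step 7
Reactants: 9 ethyl (2S,3R)-3-(4-benzyloxy-3,5-dimethoxyphenyl)-2-[2,6-dimethoxy-4-(3-methoxy-3-oxopropyl)phenoxy]-3-hydroxypropanoate
Product: 10 (1R,2R)-1-(4-benzyloxy-3,5-dimethoxyphenyl)-2-[4-(3-hydroxypropyl)-2,6-dimethoxyphenoxy]propane-1,3-diol
Conditions: LiAlH4 (3 equiv), THF, 0 °C to rt; then Na2SO4·10H2O quench
Reagents that add atoms: none
Why: hydride reduction of both esters to primary alcohols should outrun retro-aldol cleavage or enolisation of the aluminium alkoxide at low temperature, so C7 and C8 are carried through unchanged and only the descriptor at C8 switches from S to R because CH2OH ranks below C7.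

Step 8
Reactants: 10 (1R,2R)-1-(4-benzyloxy-3,5-dimethoxyphenyl)-2-[4-(3-hydroxypropyl)-2,6-dimethoxyphenoxy]propane-1,3-diol
Product: 11 (1R,2R)-1-(4-hydroxy-3,5-dimethoxyphenyl)-2-[4-(3-hydroxypropyl)-2,6-dimethoxyphenoxy]propane-1,3-diol (target; threo 7R,8R)
Conditions: H2 (1 atm), 10% Pd/C, EtOAc, rt, stopped at full conversion of 10
Reagents that add atoms: none
Why: catalytic hydrogenolysis of the aryl benzyl ether in a neutral aprotic medium is expected to be much faster than cleavage of the secondary benzylic C7–OH or of the aryl alkyl ethers, so the ring A phenol is released without touching either stereocenter.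

Compound list
1 | acetosyringone, 1-(4-hydroxy-3,5-dimethoxyphenyl)ethan-1-one | CC(=O)c1cc(OC)c(O)c(OC)c1 | starting material
2 | 1-(4-benzyloxy-3,5-dimethoxyphenyl)ethan-1-one | CC(=O)c1cc(OC)c(OCc2ccccc2)c(OC)c1 | intermediate
3 | ethyl 3-(4-benzyloxy-3,5-dimethoxyphenyl)-3-oxopropanoate | CCOC(=O)CC(=O)c1cc(OC)c(OCc2ccccc2)c(OC)c1 | intermediate
4 | ethyl 2-diazo-3-(4-benzyloxy-3,5-dimethoxyphenyl)-3-oxopropanoate | CCOC(=O)C(=[N+]=[N-])C(=O)c1cc(OC)c(OCc2ccccc2)c(OC)c1 | intermediate
5 | sinapic acid, (E)-3-(4-hydroxy-3,5-dimethoxyphenyl)prop-2-enoic acid | OC(=O)/C=C/c1cc(OC)c(O)c(OC)c1 | starting material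
6 | dihydrosinapic acid, 3-(4-hydroxy-3,5-dimethoxyphenyl)propanoic acid (not isolated) | OC(=O)CCc1cc(OC)c(O)c(OC)c1 | intermediate
7 | methyl 3-(4-hydroxy-3,5-dimethoxyphenyl)propanoate | COC(=O)CCc1cc(OC)c(O)c(OC)c1 | intermediate
8 | ethyl 3-(4-benzyloxy-3,5-dimethoxyphenyl)-2-[2,6-dimethoxy-4-(3-methoxy-3-oxopropyl)phenoxy]-3-oxopropanoate, racemic | COc1cc(C(=O)C(C(=O)OCC)Oc2c(OC)cc(CCC(=O)OC)cc2OC)cc(OC)c1OCc3ccccc3 | intermediate
9 | ethyl (2S,3R)-3-(4-benzyloxy-3,5-dimethoxyphenyl)-2-[2,6-dimethoxy-4-(3-methoxy-3-oxopropyl)phenoxy]-3-hydroxypropanoate | COc1cc([C@@H](O)[C@@H](C(=O)OCC)Oc2c(OC)cc(CCC(=O)OC)cc2OC)cc(OC)c1OCc3ccccc3 | intermediate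
10 | (1R,2R)-1-(4-benzyloxy-3,5-dimethoxyphenyl)-2-[4-(3-hydroxypropyl)-2,6-dimethoxyphenoxy]propane-1,3-diol | COc1cc([C@@H](O)[C@@H](CO)Oc2c(OC)cc(CCCO)cc2OC)cc(OC)c1OCc3ccccc3 | intermediate
11 | (1R,2R)-1-(4-hydroxy-3,5-dimethoxyphenyl)-2-[4-(3-hydroxypropyl)-2,6-dimethoxyphenoxy]propane-1,3-diol | COc1cc([C@@H](O)[C@@H](CO)Oc2c(OC)cc(CCCO)cc2OC)cc(OC)c1O | target

Total step count: 8 steps.
Longest linear sequence: 7 steps (steps 1, 2, 3, 5, 6, 7 and 8, from 1 to 11); step 4 is the side branch.

Steps most likely to fail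

1. The transfer hydrogenation, step 6. Reduction may outpace epimerisation at C8, or the bulky 2,6-dimethoxyaryloxy group may erode the syn/anti or facial discrimination. If only the facial sense is reversed, the (R,R)-catalyst would be used. The fallback changes the approach and sets both centers by an auxiliary-controlled Evans syn aldol.
   - It sets out from 7: O-alkylation with commercial (S)-4-benzyl-3-(chloroacetyl)oxazolidin-2-one (K2CO3, NaI cat., MeCN, 50 °C) should give (S)-4-benzyl-3-{2-[2,6-dimethoxy-4-(3-methoxy-3-oxopropyl)phenoxy]acetyl}oxazolidin-2-one F1.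
   - Its (Z)-boron enolate (Bu2BOTf, iPr2NEt, CH2Cl2, −78 to 0 °C, then H2O2 at pH 7) would add to commercial 4-benzyloxy-3,5-dimethoxybenzaldehyde through a Zimmerman–Traxler chair, giving the syn adduct (S)-4-benzyl-3-{(2S,3R)-3-(4-benzyloxy-3,5-dimethoxyphenyl)-2-[2,6-dimethoxy-4-(3-methoxy-3-oxopropyl)phenoxy]-3-hydroxypropanoyl}oxazolidin-2-one F2.
   - Excess LiBH4 (THF/MeOH, 0 °C to rt) would remove the auxiliary reductively and reduce the methyl ester, so the fallback comes back to the route at 10.

2. The carbenoid O–H insertion, step 5. Insertion into the doubly ortho-substituted phenol may be slow enough that the carbenoid is diverted to dimerisation, capture of adventitious water or attack on the electron-rich arenes. The fallback forms the same C8–O bond by ionic substitution.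
   - It sets out from 3: bromination with NBS (1.0 equiv, MeCN, 0 °C) should give ethyl 2-bromo-3-(4-benzyloxy-3,5-dimethoxyphenyl)-3-oxopropanoate F3.
   - Displacement of bromide by the phenoxide of 7 (K2CO3, acetone, rt) comes back to the route at 8.

3. The final hydrogenolysis, step 8. Once the para phenol is free, over-reduction by cleavage of the benzylic C7–O bond may compete. The fallback masks the three hydroxyl groups before the benzyl ether is cleaved.
   - It sets out from 10: silylation (TBSOTf, 2,6-lutidine, CH2Cl2, 0 °C) should give (1R,2R)-1-(4-benzyloxy-3,5-dimethoxyphenyl)-1,3-bis(tert-butyldimethylsilyloxy)-2-{4-[3-(tert-butyldimethylsilyloxy)propyl]-2,6-dimethoxyphenoxy}propane F4, in which the C7 oxygen is a shielded, poor leaving group.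
   - Hydrogenolysis (H2, 10% Pd/C, EtOAc) should then give 4-[(1R,2R)-1,3-bis(tert-butyldimethylsilyloxy)-2-{4-[3-(tert-butyldimethylsilyloxy)propyl]-2,6-dimethoxyphenoxy}propyl]-2,6-dimethoxyphenol F5.
   - Buffered fluoride (TBAF/AcOH, THF, rt) removes the silyl groups and comes back to the route at 11.

Further compounds
F1 | step 6 | (S)-4-benzyl-3-{2-[2,6-dimethoxy-4-(3-methoxy-3-oxopropyl)phenoxy]acetyl}oxazolidin-2-one | COC(=O)CCc1cc(OC)c(OCC(=O)N2[C@@H](Cc3ccccc3)COC2=O)c(OC)c1
F2 | step 6 | (S)-4-benzyl-3-{(2S,3R)-3-(4-benzyloxy-3,5-dimethoxyphenyl)-2-[2,6-dimethoxy-4-(3-methoxy-3-oxopropyl)phenoxy]-3-hydroxypropanoyl}oxazolidin-2-one | COc1cc([C@@H](O)[C@@H](C(=O)N2[C@@H](Cc3ccccc3)COC2=O)Oc4c(OC)cc(CCC(=O)OC)cc4OC)cc(OC)c1OCc5ccccc5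
F3 | step 5 | ethyl 2-bromo-3-(4-benzyloxy-3,5-dimethoxyphenyl)-3-oxopropanoate | CCOC(=O)C(Br)C(=O)c1cc(OC)c(OCc2ccccc2)c(OC)c1
F4 | step 8 | (1R,2R)-1-(4-benzyloxy-3,5-dimethoxyphenyl)-1,3-bis(tert-butyldimethylsilyloxy)-2-{4-[3-(tert-butyldimethylsilyloxy)propyl]-2,6-dimethoxyphenoxy}propane | COc1cc([C@@H](O[Si](C)(C)C(C)(C)C)[C@@H](CO[Si](C)(C)C(C)(C)C)Oc2c(OC)cc(CCCO[Si](C)(C)C(C)(C)C)cc2OC)cc(OC)c1OCc3ccccc3
F5 | step 8 | 4-[(1R,2R)-1,3-bis(tert-butyldimethylsilyloxy)-2-{4-[3-(tert-butyldimethylsilyloxy)propyl]-2,6-dimethoxyphenoxy}propyl]-2,6-dimethoxyphenol | COc1cc([C@@H](O[Si](C)(C)C(C)(C)C)[C@@H](CO[Si](C)(C)C(C)(C)C)Oc2c(OC)cc(CCCO[Si](C)(C)C(C)(C)C)cc2OC)cc(OC)c1O
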